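## Retrosynthetic overview

- The route rests on chain carbon C2, the tertiary carbinol bonded to C6 of the chromene, a methyl group and the C3 methylene. It is treated as the boron-bearing carbon of an isopropenyl boronate, so the C2–aryl and C3–C4 bonds are made in one three-component coupling and C2–O is derived from C2–B.
- Late disconnections: C4–H (hydrogenation of a C4 methylidene), then the furan ring of the benzofuran (O1–C2 and C3–C3a, from a terminal alkyne and an ortho-iodophenol), then C–Si and C–B.
- Coupling partners: the 6-lithio derivative of 6-bromo-7-methoxy-2,2-dimethyl-2H-chromene, isopropenyl pinacol boronate, and the enol triflate of 4-(trimethylsilyl)but-3-yn-2-one.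
- Ring order: the pyran ring of the chromene first (propargyl ether Claisen rearrangement and electrocyclisation), the furan ring in the last but one step; both benzene rings are bought.

Key step: step 4

Assumption: chain atoms are numbered as in pentan-2-ol (C1 methyl, C2 carbinol, C3 methylene, C4 methine, C5 methyl), and the ligand antipode written in step 4 is taken to be the one that gives the 2R boronate; if it proves mismatched, its mirror-image ligand is used with no other change. In step 8, whichever ligand antipode gives the 4S centre is meant.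

## Route

Step 1
Reactants: 1 4-bromo-3-methoxyphenol; 2 3-chloro-3-methylbut-1-yne
Product: 3 1-bromo-2-methoxy-4-[(2-methylbut-3-yn-2-yl)oxy]benzene
Conditions: DBU, CuCl2·2H2O (cat.), MeCN, 0 °C → rt
Reagents that add atoms: none
Why: Copper-catalysed O-propargylation of a phenol with a tertiary propargylic chloride is the standard entry to 1,1-dimethylpropargyl aryl ethers, and the aryl bromide and methoxy group are inert to it.

Step 2
Reactants: 3 1-bromo-2-methoxy-4-[(2-methylbut-3-yn-2-yl)oxy]benzene
Product: 4 6-bromo-7-methoxy-2,2-dimethyl-2H-chromene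
Conditions: N,N-diethylaniline, 180 °C
Reagents that add atoms: none
Why: Aromatic propargyl Claisen rearrangement, then enolisation, 1,5-hydrogen shift and oxa-6π electrocyclisation, closes the pyran ring; attack at the ring position para to the methoxy group should dominate because the position between the two oxygens is blocked by the methoxy group, which the neighbouring bromine buttresses, and the minor 5-methoxy isomer is removed by chromatography.

Step 3
Reactants: 5 4-(trimethylsilyl)but-3-yn-2-one
Product: 6 4-(trimethylsilyl)but-1-en-3-yn-2-yl trifluoromethanesulfonate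
Conditions: KN(SiMe3)2, THF, −78 °C; PhNTf2, −78 → 0 °C
Reagents that add atoms: N-phenylbis(trifluoromethanesulfonimide), O=S(=O)(N(c1ccccc1)S(=O)(=O)C(F)(F)F)C(F)(F)F
Why: Kinetic deprotonation of the methyl ketone by a hindered, non-nucleophilic amide base (the silyl group shields the alkyne terminus from conjugate addition) and O-sulfonylation of the enolate is the usual enol triflate synthesis.

Step 4
Reactants: 4 6-bromo-7-methoxy-2,2-dimethyl-2H-chromene; 7 4,4,5,5-tetramethyl-2-(prop-1-en-2-yl)-1,3,2-dioxaborolane; 6 4-(trimethylsilyl)but-1-en-3-yn-2-yl trifluoromethanesulfonate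
Product: 10 2-[(2R)-2-(7-methoxy-2,2-dimethyl-2H-chromen-6-yl)-4-methylidene-6-(trimethylsilyl)hex-5-yn-2-yl]-4,4,5,5-tetramethyl-1,3,2-dioxaborolane, via (7-methoxy-2,2-dimethyl-2H-chromen-6-yl)lithium 8 (not isolated), via lithium aryl(isopropenyl)(pinacolato)borate 9 (not isolated)
Conditions: t-BuLi (2 equiv), Et2O, −78 °C; 7, −78 °C → rt; solvent exchange to THF; 6, KOSO2CF3, Pd(OAc)2 (cat.), (Rp,Rp)-MandyPhos [(Rp,Rp)-1,1'-bis(diphenylphosphino)-2,2'-bis((S)-α-(dimethylamino)benzyl)ferrocene, C52H50FeN2P2] (cat.), 60 °C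
Reagents that add atoms: none
Why: Bromine–lithium exchange gives aryllithium 8, which adds to boron of 7 to give four-coordinate borate 9; oxidative addition of triflate 6 to zerovalent palladium gives a cationic enynyl complex of divalent palladium that binds the isopropenyl π-bond of 9, the aryl group shifts from boron to the internal alkene carbon anti to palladium (1,2-metallate shift), and reductive elimination from the alkyl(enynyl)palladium joins C3 to C4. The closest known reaction type is the enantioselective palladium/MandyPhos conjunctive cross-coupling of α-substituted alkenylboron ate complexes with alkenyl triflates, which gives tertiary boronic esters. No ring is closed. C2 is the only new stereocentre and is set by the chiral bisphosphine on palladium, which selects the enantiotopic face of the isopropenyl group that is bound before the anti migration. The step needs the metallate shift to outrun direct aryl transfer from boron to palladium; the pinacol ligand on boron favours the shift, and KOSO2CF3 removes the bromide left by the exchange as KBr so that the cationic palladium keeps its free site. The alkylpalladium intermediate has no hydrogen on C2, so β-hydride elimination cannot compete with reductive elimination.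

Step 5
Reactants: 10 2-[(2R)-2-(7-methoxy-2,2-dimethyl-2H-chromen-6-yl)-4-methylidene-6-(trimethylsilyl)hex-5-yn-2-yl]-4,4,5,5-tetramethyl-1,3,2-dioxaborolane
Product: 11 (2S)-2-(7-methoxy-2,2-dimethyl-2H-chromen-6-yl)-4-methylidene-6-(trimethylsilyl)hex-5-yn-2-ol
Conditions: H2O2 (30% aq.), NaOH (aq.), THF, 0 °C → rt
Reagents that add atoms: hydrogen peroxide, OO
Why: In this boronate oxidation hydroperoxide adds to boron and C2 migrates to oxygen with retention, so the 2R boronate gives the 2S alcohol (the descriptor changes only because oxygen outranks the aryl carbon), and the non-electrophilic oxidant leaves the enyne and chromene alkene alone.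

Step 6
Reactants: 11 (2S)-2-(7-methoxy-2,2-dimethyl-2H-chromen-6-yl)-4-methylidene-6-(trimethylsilyl)hex-5-yn-2-ol
Product: 12 (2S)-2-(7-methoxy-2,2-dimethyl-2H-chromen-6-yl)-4-methylidenehex-5-yn-2-ol
Conditions: K2CO3 (cat.), MeOH, rt
Reagents that add atoms: none
Why: Base-catalysed methanolysis of the alkynyl C–Si bond (protodesilylation) frees the terminal alkyne without touching the tertiary alcohol or either alkene.

Step 7
Reactants: 12 (2S)-2-(7-methoxy-2,2-dimethyl-2H-chromen-6-yl)-4-methylidenehex-5-yn-2-ol; 13 1-(2,4-dihydroxy-5-iodophenyl)ethan-1-one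
Product: 15 1-{6-hydroxy-2-[(4S)-4-hydroxy-4-(7-methoxy-2,2-dimethyl-2H-chromen-6-yl)pent-1-en-2-yl]-1-benzofuran-5-yl}ethan-1-one, via ortho-alkynylphenol 14 (not isolated)
Conditions: PdCl2(PPh3)2 (cat.), CuI (cat.), Et3N, DMF, 60 °C, degassed
Reagents that add atoms: none
Why: Sonogashira coupling at the aryl iodide is followed in the same flask by 5-endo-dig addition of the adjacent phenol oxygen to the metal-activated alkyne (tandem coupling–heteroannulation, as used for 2-alkenyl-5-acetyl-6-hydroxybenzofurans); only the hydroxyl ortho to iodine can close the furan, which fixes the 5-acetyl-6-hydroxy pattern, and the other hydroxyl stays hydrogen-bonded to the acetyl group.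

Step 8
Reactants: 15 1-{6-hydroxy-2-[(4S)-4-hydroxy-4-(7-methoxy-2,2-dimethyl-2H-chromen-6-yl)pent-1-en-2-yl]-1-benzofuran-5-yl}ethan-1-one
Product: 16 1-{6-hydroxy-2-[(2S,4S)-4-hydroxy-4-(7-methoxy-2,2-dimethyl-2H-chromen-6-yl)pentan-2-yl]-1-benzofuran-5-yl}ethan-1-one (target, CNP0233723.1)
Conditions: H2 (20 bar), [Rh(nbd)(BINAP)]BF4 (cat., the enantiomer that gives (2S,4S)-16), CH2Cl2, rt, stopped after one equivalent of H2
Reagents that add atoms: none
Why: In this hydroxyl-directed homogeneous hydrogenation the tertiary hydroxyl and the 1,1-disubstituted alkene chelate the cationic rhodium, which confines reduction to that alkene and spares the chromene alkene, the aryl ketone and the benzofuran; because the remote carbinol centre (methyl against aryl) distinguishes the alkene faces only weakly, the C2-symmetric bisphosphine is relied on to deliver hydrogen to the Re face of C4 and set the 4S centre, and the elevated pressure suppresses alkene isomerisation.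

## Compound list

1 | 4-bromo-3-methoxyphenol | COc1cc(O)ccc1Br | starting material
2 | 3-chloro-3-methylbut-1-yne | CC(C)(Cl)C#C | starting material
3 | 1-bromo-2-methoxy-4-[(2-methylbut-3-yn-2-yl)oxy]benzene | COc1cc(OC(C)(C)C#C)ccc1Br | intermediate
4 | 6-bromo-7-methoxy-2,2-dimethyl-2H-chromene | COc1cc2OC(C)(C)C=Cc2cc1Br | intermediate
5 | 4-(trimethylsilyl)but-3-yn-2-one | CC(=O)C#C[Si](C)(C)C | starting material
6 | 4-(trimethylsilyl)but-1-en-3-yn-2-yl trifluoromethanesulfonate | C=C(OS(=O)(=O)C(F)(F)F)C#C[Si](C)(C)C | intermediate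
7 | 4,4,5,5-tetramethyl-2-(prop-1-en-2-yl)-1,3,2-dioxaborolane | CC(=C)B1OC(C)(C)C(C)(C)O1 | starting material
8 | (7-methoxy-2,2-dimethyl-2H-chromen-6-yl)lithium, formed in the flask | [Li]c1cc2C=CC(C)(C)Oc2cc1OC | intermediate
9 | lithium (7-methoxy-2,2-dimethyl-2H-chromen-6-yl)(prop-1-en-2-yl)(pinacolato)borate, formed in the flask | [Li+].COc1cc2OC(C)(C)C=Cc2cc1[B-]1(C(C)=C)OC(C)(C)C(C)(C)O1 | intermediate
10 | 2-[(2R)-2-(7-methoxy-2,2-dimethyl-2H-chromen-6-yl)-4-methylidene-6-(trimethylsilyl)hex-5-yn-2-yl]-4,4,5,5-tetramethyl-1,3,2-dioxaborolane | COc1cc2c(cc1[C@@](C)(B3OC(C)(C)C(C)(C)O3)CC(=C)C#C[Si](C)(C)C)C=CC(C)(C)O2 | intermediate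
11 | (2S)-2-(7-methoxy-2,2-dimethyl-2H-chromen-6-yl)-4-methylidene-6-(trimethylsilyl)hex-5-yn-2-ol | COc1cc2c(cc1[C@@](C)(O)CC(=C)C#C[Si](C)(C)C)C=CC(C)(C)O2 | intermediate
12 | (2S)-2-(7-methoxy-2,2-dimethyl-2H-chromen-6-yl)-4-methylidenehex-5-yn-2-ol | COc1cc2c(cc1[C@@](C)(O)CC(=C)C#C)C=CC(C)(C)O2 | intermediate
13 | 1-(2,4-dihydroxy-5-iodophenyl)ethan-1-one | CC(=O)c1cc(I)c(O)cc1O | starting material
14 | 1-{2,4-dihydroxy-5-[(5S)-5-hydroxy-5-(7-methoxy-2,2-dimethyl-2H-chromen-6-yl)-3-methylidenehex-1-yn-1-yl]phenyl}ethan-1-one, formed in the flask | COc1cc2c(cc1[C@@](C)(O)CC(=C)C#Cc1cc(C(C)=O)c(O)cc1O)C=CC(C)(C)O2 | intermediate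
15 | 1-{6-hydroxy-2-[(4S)-4-hydroxy-4-(7-methoxy-2,2-dimethyl-2H-chromen-6-yl)pent-1-en-2-yl]-1-benzofuran-5-yl}ethan-1-one | COc1cc2c(cc1[C@@](C)(O)CC(=C)c1cc3cc(C(C)=O)c(O)cc3o1)C=CC(C)(C)O2 | intermediate
16 | 1-{6-hydroxy-2-[(2S,4S)-4-hydroxy-4-(7-methoxy-2,2-dimethyl-2H-chromen-6-yl)pentan-2-yl]-1-benzofuran-5-yl}ethan-1-one | COc1cc2c(cc1[C@@](C)(O)C[C@H](C)c1cc3cc(C(C)=O)c(O)cc3o1)C=CC(C)(C)O2 | target

## Step count and risks

Total step count: 8. Longest linear sequence: 7 steps (steps 1, 2, 4, 5, 6, 7, 8 from compound 1); step 3 is a one-step branch.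

Steps most likely to fail:

1. Step 4. The ortho-methoxyaryl group may be slow to migrate onto a carbon that becomes quaternary, so that direct aryl transfer from boron to palladium (Suzuki-type coupling) or protodeboronation of the borate takes over, or the enantioface selection may be weak. The fallback is a lithiation–borylation that sets out from compounds 4 and 6 and comes back at compound 10. Bromide 4 is lithiated (t-BuLi, THF, −78 °C) and acylated with N-methoxy-N-methylacetamide to give 1-(7-methoxy-2,2-dimethyl-2H-chromen-6-yl)ethan-1-one F1. Asymmetric transfer hydrogenation (RuCl[(R,R)-TsDPEN](p-cymene), HCO2H/Et3N) should give (1R)-1-(7-methoxy-2,2-dimethyl-2H-chromen-6-yl)ethan-1-ol F2, and i-Pr2NCOCl/Et3N converts it to (1R)-1-(7-methoxy-2,2-dimethyl-2H-chromen-6-yl)ethyl N,N-di(propan-2-yl)carbamate F3. Triflate 6 is coupled with IZnCH2B(pin) under Pd(PPh3)4 in THF to give 4,4,5,5-tetramethyl-2-[2-methylidene-4-(trimethylsilyl)but-3-yn-1-yl]-1,3,2-dioxaborolane F4. Deprotonation of F3 with s-BuLi (Et2O, −78 °C) and addition of F4 gives the borate with retention at carbon; MgBr2·OEt2/MeOH then promotes 1,2-migration of the allylic group with loss of the carbamate. The overall result is replacement of the carbinol hydrogen by the allylic carbon and of oxygen by boron, which for the 1R carbamate is boronate 10.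

2. Step 8. Facial selection at C4 may be poor (a mismatched or weakly discriminating catalyst–substrate pair), the alkene may isomerise into the trisubstituted position, or the chromene alkene may be over-reduced. The fallback removes the hydroxyl direction and relies on an undirected, catalyst-controlled hydrogenation; it sets out from compound 15 and comes back at compound 16. Both hydroxyls are silylated (Me3SiCl, imidazole, DMF) to give 1-{2-[(4S)-4-(7-methoxy-2,2-dimethyl-2H-chromen-6-yl)-4-[(trimethylsilyl)oxy]pent-1-en-2-yl]-6-[(trimethylsilyl)oxy]-1-benzofuran-5-yl}ethan-1-one F5. The 2-heteroaryl-1-alkene is hydrogenated at 1 bar H2 with [Ir(cod)((S)-t-Bu-PHOX)][B(C6H3-3,5-(CF3)2)4] in CH2Cl2, where terminal 1,1-disubstituted alkenes react well ahead of the cyclic disubstituted chromene alkene, to give 1-{2-[(2S,4S)-4-(7-methoxy-2,2-dimethyl-2H-chromen-6-yl)-4-[(trimethylsilyl)oxy]pentan-2-yl]-6-[(trimethylsilyl)oxy]-1-benzofuran-5-yl}ethan-1-one F6. Bu4NF in THF at 0 °C removes both silyl groups to give 16.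

3. Step 3. The amide base may add in conjugate fashion to the ynone or the enolate may self-condense before it is trapped, and the small, labile triflate may be lost on isolation. The fallback generates the enolate indirectly; it sets out from compound 5 and comes back at compound 6. Soft enolisation (Me3SiOSO2CF3, Et3N, CH2Cl2, 0 °C) gives trimethyl{[4-(trimethylsilyl)but-1-en-3-yn-2-yl]oxy}silane F7, which is purified by distillation. MeLi in THF at 0 °C cleaves the O–Si bond to give the amine-free lithium enolate, which is trapped with PhNTf2 to give 6, used as a stock solution.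

## Further compounds

F1 | step 4 | 1-(7-methoxy-2,2-dimethyl-2H-chromen-6-yl)ethan-1-one | CC(=O)c1cc2C=CC(C)(C)Oc2cc1OC
F2 | step 4 | (1R)-1-(7-methoxy-2,2-dimethyl-2H-chromen-6-yl)ethan-1-ol | C[C@@H](O)c1cc2C=CC(C)(C)Oc2cc1OC
F3 | step 4 | (1R)-1-(7-methoxy-2,2-dimethyl-2H-chromen-6-yl)ethyl N,N-di(propan-2-yl)carbamate | C[C@@H](OC(=O)N(C(C)C)C(C)C)c1cc2C=CC(C)(C)Oc2cc1OC
F4 | step 4 | 4,4,5,5-tetramethyl-2-[2-methylidene-4-(trimethylsilyl)but-3-yn-1-yl]-1,3,2-dioxaborolane | C=C(CB1OC(C)(C)C(C)(C)O1)C#C[Si](C)(C)C
F5 | step 8 | 1-{2-[(4S)-4-(7-methoxy-2,2-dimethyl-2H-chromen-6-yl)-4-[(trimethylsilyl)oxy]pent-1-en-2-yl]-6-[(trimethylsilyl)oxy]-1-benzofuran-5-yl}ethan-1-one | COc1cc2c(cc1[C@@](C)(O[Si](C)(C)C)CC(=C)c1cc3cc(C(C)=O)c(O[Si](C)(C)C)cc3o1)C=CC(C)(C)O2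
F6 | step 8 | 1-{2-[(2S,4S)-4-(7-methoxy-2,2-dimethyl-2H-chromen-6-yl)-4-[(trimethylsilyl)oxy]pentan-2-yl]-6-[(trimethylsilyl)oxy]-1-benzofuran-5-yl}ethan-1-one | COc1cc2c(cc1[C@@](C)(O[Si](C)(C)C)C[C@H](C)c1cc3cc(C(C)=O)c(O[Si](C)(C)C)cc3o1)C=CC(C)(C)O2
F7 | step 3 | trimethyl{[4-(trimethylsilyl)but-1-en-3-yn-2-yl]oxy}silane | C=C(O[Si](C)(C)C)C#C[Si](C)(C)C
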